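At 12 h, when delta and theta are read, the length of a chain is a quotient of two fractions: the fraction of the charged Z standing as J, over the chains begun per Z charged.

| flask | Z | L | D | remark | time |
|---|---|---|---|---|---|
| Wednesday's | 0.18 M | 4.8 mM | 2.5 mol% | run made earlier |  |
| Monday's | 0.48 M | 4.8 mM | 2.5 mol% | run made earlier |  |
| Friday's | 0.82 M | 4.8 mM | 2.5 mol% | run made earlier |  |
| delta | 0.24 M | 4.80 mM | 2.5 mol% |  | 12 h |
| theta | 0.80 M | 4.80 mM | 2.5 mol% |  | 12 h |

- Wednesday's (time / h: J / %): 0.833: 8.1; 2.00: 17.8; 4.00: 32.7; 6.00: 43.8; 8.00: 52.7
- Monday's (time / h: J / %): 0.833: 21.4; 2.00: 45.8; 4.00: 69.2; 6.00: 81.7; 8.00: 87.5
- Friday's (time / h: J / %): 0.833: 35.8; 2.00: 65.4; 4.00: 86.3; 6.00: 93.3; 8.00: 95.8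

(each reading ± 0.3 percentage points)

- the average divides the monomer in chains by the number of chains begun, living and dead together
- the numbers in the tables scatter with a standard deviation of 0.3 percentage points
- the earlier runs do not show the number of chains; that part of a forecast is a guess

* which of the two ends with the longer chains by the average number of monomer units in a chain (chains begun, living or dead) ("neither" if they lie within 10%) (delta / theta / neither)
* average number of monomer units in a chain (chains begun, living or dead) at the end, delta
* average number of monomer units in a chain (chains begun, living or dead) at the end, theta

Two extreme flasks give that quotient by a reckoning in the head. In the first, each D begins one chain and L begins none, so chains per Z equal the loading of D. With the whole charge in chains, the length is then the ceiling length 40.0, one over the loading, which is the monomer-to-initiator ratio. In the second, each L begins a chain as well, adding 0.0200 chains per Z in delta and 0.00600 in theta.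

The fraction in J comes from the runs. If, at equal loading, the first-order rate constant is taken as proportional to the Z charged, this reckoning puts the fraction not in J in delta at Wednesday's last one raised to the power 2.00, which gives an estimate of 0.776 in J. Theta is charged close to Friday's run, and this reckoning takes that run's last reading, 95.8% at 8.00 h, as the estimate for theta. The first extreme then gives 31.1 and 38.3, the second 17.3 and 30.9.

The first readings help to place the real flask, if chains begun by L grow like the others. The first-order rate constants of Wednesday's and Friday's runs should then stand in the ratio 0.368, whereas with D as the starter they should stand in the ratio 0.220. The first readings of those two runs give a ratio of 0.191, farther from the former than from the latter, so this reckoning places delta and theta near the first extreme, though the chain count stays a guess.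

The forecast names theta, with 30 for delta, slightly below this reckoning, and 38 for theta: “Theta is longer either way, but chain count remains a guess”.

The flasks give 30.5 for delta and 38.5 for theta, so theta is longer.

    Z + D → G + J (k = 17.0 /M/h)
    Z + G → J + G, rate k2*[G]*[Z] (k = 28.0 /M/h)
    J + G → Z + G, rate k3*[G] as long as [J] is above zero (k = 0.670 /h)
    L + Z → X (k = 23.0 /M/h)

In delta at 12.0 h, with D at 0% of its charge, J is still made 2.19 times as fast as it is used up, each step taken net. Its J then stands at 76.2% of the charge, which against the ceiling of 40.0 is a length of 30.5. One more flask, like delta but with 1.5 mol% of D, has a ceiling of 66.7, holds 61.6% as J, and ends at 41.0.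

The data are simulated on assumed constants; scatter was added.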